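You ask whether this flask's excess of right-handed substrate reaches 80 %, and how high that excess climbs.

* whether the excess of right-handed substrate over left-handed substrate among what is left of the two reaches 80 % by 3.0 d (yes / no)
* the highest excess of right-handed substrate over left-handed substrate among what is left of the two up to 3.0 d

common to all: gas 0.58 mM (held); free catalyst 0.18 mM
- south-east: left-handed substrate 0.0074 M; right-handed substrate 0.0074 M; added ligand 0.35 mM; run made earlier
- south-west: left-handed substrate 0.017 M; right-handed substrate 0.017 M; added ligand 0.35 mM; run made earlier
- north-west: left-handed substrate 0.011 M; right-handed substrate 0.011 M; added ligand 0.17 mM; run made earlier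
- flask: left-handed substrate 0.011 M; right-handed substrate 0.011 M; added ligand 0.35 mM; time 3.0 d

- south-east (time / h: right-handed substrate / %, left-handed substrate / %): 8.00: 50, 30; 15.0: 46, 11; 25.0: 44, 2; 30.0: 45, 0; 40.0: 41, 3
- south-west (time / h: right-handed substrate / %, left-handed substrate / %): 4.00: 53, 43; 10.0: 49, 36; 20.0: 46, 23; 30.0: 45, 7; 40.0: 47, 3
- north-west (time / h: right-handed substrate / %, left-handed substrate / %): 3.00: 49, 40; 6.00: 52, 36; 12.0: 44, 24; 25.0: 44, 8; 40.0: 41, 0

(standard deviation of a reading: 2 percentage points)

- free catalyst is single-handed; left-handed substrate and right-handed substrate are mirror images of each other, charged as a racemate, each of them at the stated concentration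
- at the start none of partner is dissolved
- steps under discussion: free catalyst + left-handed substrate <-> catalyst intermediate A; free catalyst + right-handed substrate <-> catalyst intermediate B; partner + catalyst intermediate A -> free catalyst + left-handed product; partner + catalyst intermediate B -> free catalyst + right-handed product; 2 partner -> self-condensation product; gas <-> partner; free catalyst + added ligand <-> idle complex

Your forecast says yes and 99.5 %, on the ground that “No listed step racemises the substrate or regenerates the left-handed form, so the excess keeps rising”. My own quick number comes from counting half-lives.

1. The south-west run had a heavier charge than your flask, 0.017 M of each substrate against 0.011 M, with the same catalyst and ligand. Its readings at 40.0 h give 88.0 % excess, but with a scatter of 2 percentage points on a reading as low as 3 %, that does not show the run past 80 %. Your flask has longer, up to 3.0 d, so the answer waits for the count of half-lives.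

2. In the south-east run, the readings of c(left-handed substrate) fell from 30 % to 11 % in 7.00 h, so by these two readings it halved about every 4.84 h. Call this the tail half-life: the time c(left-handed substrate) takes to halve once it is low, a pseudo-first-order half-life.

3. From 40.0 h to 3.0 d fit 6.62 tail half-lives. Taking the south-west reading of 3 % as a rough start for your flask, they bring it down to 0.0306 %.

4. Against the south-east reading of 41 % right-handed substrate, that gives 99.9 % excess, above your 99.5 %. A reading scatters by 2 points, so treat this as a rough figure, but it stands above 80 %, so I also say yes.

The flask gives yes and 99.9 %.

    free catalyst + left-handed substrate ⇌ catalyst intermediate A (K = 160 /M, k = 161 /M/min)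
    free catalyst + right-handed substrate ⇌ catalyst intermediate B (K = 149 /M, k = 90.6 /M/min)
    partner + catalyst intermediate A → free catalyst + left-handed product (k = 810 /M/min)
    partner + catalyst intermediate B → free catalyst + right-handed product (k = 29.6 /M/min)
    2 partner → self-condensation product (k = 1.99 /M/min)
    gas ⇌ partner, rate k6*(csat - [partner]) (kL = 0.0273 /min)
    free catalyst + added ligand ⇌ idle complex, settled at all times (K = 5600 /M)

The flask reached 80 % at 1.24 d, with 45.0 % of the two substrates charged still there as right-handed substrate. Between 1.50 d and 3.00 d fit 7.44 tail half-lives, which take the flask's 2.46 % of left-handed substrate to 0.0142 %; the flask held 0.0224 %. In the south-west run, 4.84 h takes the reading of 7 % at 30.0 h to 1.67 % at 40.0 h, where the reading was 3 %.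

(The runs stem from a simulated flask for substances that don't exist, noise included.)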